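The numbers are assumed.

At early times substrate pairs into target, and the question is how far that pairing gets by the end of each flask.

    substrate + substrate ⇌ target (K1 = 30.6 M⁻¹, k1 = 0.00221 M⁻¹ min⁻¹)
    target ⇌ isomer of the product (K2 = 1.43, k2 = 1.42 × 10⁻⁴ min⁻¹)

| flask | substrate | time |
|---|---|---|
| Wednesday's | 0.10 M | 25 h |
| Sunday's | 0.10 M | 40 h |

* which of these there is most of at the end, counted by the substrate in it, Wednesday's (isomer of the product / substrate / target)
* which of these there is most of at the end, counted by the substrate in it, Sunday's (isomer of the product / substrate / target)
* amount of the one of these that there is most of at the end, in percent of the substrate charged, Wednesday's
* amount of the one of these that there is most of at the end, in percent of the substrate charged, Sunday's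

- Each pairing takes two substrate, so c(substrate) falls at twice the first rate constant times its square. While the back run is small, the share of substrate left is one over one plus the pairing number.
- That number is 0.663 for Wednesday's and 1.06 for Sunday's. The pairing number (a Damköhler number) is twice the rate constant times the charge times the time: the run counted in first half-lives of the substrate, here 37.7 h.
- I read off 60.1% left on Wednesday's and 48.5% on Sunday's.
- Is one number enough? If the whole rest of Wednesday's were target, pairing would still run 5.55 times the back run, so I expect a little more substrate than my share.
- On Sunday's the rest, 51.5%, is slightly more than the substrate share, but target must divide it with the isomer of the product. I commit to substrate leading in both flasks.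
- The forecast says substrate at 62% for Wednesday's and substrate at 52% for Sunday's, from “a quick rough run through the rates, not an exact solution”. It names the same species, and its figures stand 1.9 percentage points and 3.5 points above mine, on the side the back run points to.
- Wednesday's flask gives substrate at 61.8%. Sunday's flask gives substrate at 51.6%.
- Sunday's substrate moves by the same margin at 0.129 M of charge or at 53.5 h of time, and these give pairing numbers of 1.37 and 1.42.
- For Wednesday's flask charged with 0.40 M, the pairing number is 2.65, which leaves a share of 27.4% and points to target leading. That flask gives target at 60.8%, with substrate at 30.0%.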